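Count what the partner can buy before asking any curve for a peak.

in all of them: catalyst 5.6 mM
- west: substrate 0.074 M; partner 0.088 M; run made earlier
- south-west: substrate 0.17 M; partner 0.088 M; run made earlier
- north-west: substrate 0.11 M; partner 0.18 M; run made earlier
- flask: substrate 0.11 M; partner 0.0880 M; time 15 d

| run | time / d | target / % | substrate / % |
|---|---|---|---|
| west | 0.167 | 14.9 | 85.6 |
| west | 0.833 | 21.2 | 76.1 |
| west | 4.00 | 4.0 | 91.9 |
| west | 20.0 | 0.3 | 98.0 |
| south-west | 0.167 | 12.5 | 87.2 |
| south-west | 0.833 | 16.6 | 81.1 |
| south-west | 4.00 | 4.9 | 90.1 |
| south-west | 20.0 | 0 | 97.3 |
| north-west | 0.167 | 24.9 | 73.4 |
| north-west | 0.833 | 35.7 | 60.4 |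
| north-west | 4.00 | 9.6 | 84.1 |
| north-west | 20.0 | 0.1 | 95.7 |

(standard deviation of a reading: 0.5 percentage points)

1. time up to 15 d at which target stands highest
2. the amount of target, in percent of the substrate charged, at that time
3. earliest time at which at least nineteen twentieths of that best amount are there, in d
4. latest time at which they still are, in d

- the analysis behind the earlier runs scatters by 0.5 percentage points, standard deviation

I built this flask up by hand. With the main step alone, substrate + partner to target, partner is the limiting reagent, its charge of 0.0880 M standing below the 0.11 M of substrate, and target could reach 80.0 % of the substrate charged.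

The runs stopped far short of such figures: the west run read 21.2 % at 0.833 d, then 4.0 % at 4.00 d with substrate back at 91.9 %. So I added a second process, a loss of partner on its own competing with the main step. With c(substrate) taken at its charge, my estimate of the top amount, in percent of the substrate charged, then comes to c(partner) divided by the sum of c(substrate) and a constant. The highest readings of the west and south-west runs gave that constant as 0.341 M and 0.360 M, and their mean, 0.351 M, I called the break-even concentration, the c(substrate) at which partner reaches target and is lost in equal shares. The north-west run, with twice the partner, gave a higher 0.394 M, so I held the rule to c(partner) of 0.0880 M. For the flask it gave 19.1 %, about a quarter of the main-step figure.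

The rest, target returning to substrate and the 4.1 percentage points missing from the west run at 4.00 d, I did not add again, since the readings behind the constant already contain it. Those readings were taken at a fixed time, though, and can stand under the true top.

The forecast, on the grounds that “the partner drives substrate to target, and target reverts to substrate”, put target at 20.5 % at 0.58 d, with the window from 0.38 d to 0.85 d, above my figure.

The flask gave 20.5 % at 0.623 d, with the window from 0.412 d to 0.923 d, and that top amount stood 1.4 points above my reckoning.

    substrate + partner ⇌ target (K = 19.0 L mol⁻¹, k = 0.560 L mol⁻¹ h⁻¹)
    substrate + partner ⇌ isomer of the product (K = 34.0 L mol⁻¹, k = 0.0250 L mol⁻¹ h⁻¹)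
    target + catalyst ⇌ isomer of the product + catalyst, rate k3*[catalyst]*[target] forward; the back reaction follows from the equilibrium constant (k = 0.310 L mol⁻¹ h⁻¹)
    partner → decomposed reagent (k = 0.0860 h⁻¹)

At the start of the flask, the conversion of partner into decomposed reagent used partner 1.4 times as fast as the forward conversion of substrate + partner into target, and 16.6 % of the partner's charge stood at 0.623 d. That ratio puts the forward break-even at 0.154 M, lower than the 0.351 M read from the runs, yet with 0.28 M of substrate and the same partner 0.351 M gives 13.9 % against the 15.0 % of that neighbour flask.

The earlier runs and the new flask stem from a simulated flask with constants of no real substance, and the scatter is random.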